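A direct plan would make the γ-pyrone first and grow ring A onto it. The pyranone A1, 2-(3,4,5-trimethoxyphenyl)-4H-pyran-4-one, would be lithiated next to the ring oxygen and added to dimethyl squarate A2 to give carbinol A3, the carbinol would be benzylated to ether A4, and A4 would be heated so that cyclobutenone opening and 6π closure would give the 8-benzyloxy-5-hydroxyflavone A5; methylation of the 5-OH and hydrogenolysis would finish.
Its weakest steps would be:
- the deprotonation of the pyranone and the capture of the vinyllithium by the squarate: the pyranone is base-labile, the lithio species could open to an ynone enolate or form at C3/C5, and the whole plan would rest on it;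
- the benzylation of the hindered, strained tertiary carbinol, which with the later methylation and hydrogenolysis would spend three steps only on telling the C5 and C8 oxygens apart, the last with the risk of reducing C2=C3 on the final material;
- the thermal ring expansion, which would have to be run dilute on late material.

**Plan of the new route**
The retrosynthesis cuts C4–C4a (Friedel–Crafts acylation) and then both C–O bonds at C2, giving 3,4,5-trimethoxybenzene-1,2-diol and an arylpropiolate. Rings A and B come from commercial aromatics and ring C is formed last.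
The feature used is that O1 (on C8a) and the 8-OH (on C8) are ortho oxygens of ring A, a catechol in which only the C8a oxygen has a free ortho carbon (C4a–H). Both oxygens are first tied to C2 in a 1,3-benzodioxole ketal; acid opens it and only the enol ether on the C8a oxygen can acylate, so the 8-OH emerges free.
No pyranone is metalated, no protecting group is used, and nothing is thermolysed or hydrogenated at the end.

Key step: step 5

Remark (assumption): step 3 is written as giving the closed ketal 8. If part of the material stays as an open-chain mono-adduct, it would be carried along, because step 5 passes through the same ring-opened species.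

Step 1
Reactants: 1 5-ethynyl-1,2,3-trimethoxybenzene; 2 ethyl chloroformate
Product: 4 ethyl 3-(3,4,5-trimethoxyphenyl)prop-2-ynoate, via lithium acetylide 3 (not isolated)
Conditions: n-BuLi (1.05 equiv), THF, −78 °C; 2 (1.3 equiv), −78 °C → 0 °C; aq. NH4Cl
Reagents that add atoms: ethyl chloroformate (2), CCOC(=O)Cl
Why: Deprotonation of the terminal alkyne and C-acylation of the lithium acetylide with a chloroformate is the standard route to arylpropiolates.

Step 2
Reactants: 5 3,4,5-trimethoxyphenol
Product: 7 3,4,5-trimethoxybenzene-1,2-diol, via ortho-quinone 6 (not isolated)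
Conditions: IBX (1.1 equiv), DMF, rt, dark; then aq. Na2S2O4 (excess), rt; work-up under Ar
Reagents that add atoms: 2-iodoxybenzoic acid (IBX), O=C1OI(=O)(O)c2ccccc12
Why: In the IBX ortho-oxygenation of electron-rich phenols the phenol binds to pentavalent iodine and oxygen is delivered to the ortho carbon (the two ortho positions of 5 are equivalent and free, the para position carries a methoxy group), the catechol is oxidised on to ortho-quinone 6, and dithionite reduces 6 in the same flask to catechol 7.

Step 3
Reactants: 7 3,4,5-trimethoxybenzene-1,2-diol; 4 ethyl 3-(3,4,5-trimethoxyphenyl)prop-2-ynoate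
Product: 8 rac-ethyl 2-[4,5,6-trimethoxy-2-(3,4,5-trimethoxyphenyl)-1,3-benzodioxol-2-yl]acetate
Conditions: Cs2CO3 (0.3 equiv), DMF (degassed), 60 °C, Ar
Reagents that add atoms: none
Why: Double oxa-Michael addition of a catechol to an activated alkyne, the known route to 2,2-disubstituted 1,3-benzodioxoles: one catecholate oxygen adds to the ynoate β-carbon and the neighbouring phenol then adds to the same carbon by 5-exo-trig closure; either oxygen may add first since both paths converge on 8, and the ketal carbon forms racemic and is destroyed in step 5.

Step 4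
Reactants: 8 rac-ethyl 2-[4,5,6-trimethoxy-2-(3,4,5-trimethoxyphenyl)-1,3-benzodioxol-2-yl]acetate
Product: 9 rac-2-[4,5,6-trimethoxy-2-(3,4,5-trimethoxyphenyl)-1,3-benzodioxol-2-yl]acetic acid
Conditions: LiOH·H2O (3 equiv), THF–MeOH–H2O, rt; 1 M HCl to pH 3, 0 °C
Reagents that add atoms: lithium hydroxide, [Li+].[OH-]
Why: Saponification of an unhindered ethyl ester; the diaryl ketal should be inert to hydroxide and to brief cold dilute acid, and any retro-oxa-Michael opening would only give a β-aryloxycinnamic acid that enters step 5 through the same cation.

Step 5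
Reactants: 9 rac-2-[4,5,6-trimethoxy-2-(3,4,5-trimethoxyphenyl)-1,3-benzodioxol-2-yl]acetic acid
Product: 12 8-hydroxy-5,6,7-trimethoxy-2-(3,4,5-trimethoxyphenyl)-4H-chromen-4-one (8-hydroxy-5,6,7,3',4',5'-hexamethoxyflavone), via oxocarbenium ion 10 (not isolated), via enol-ether acid 11 (not isolated)
Conditions: Eaton's reagent (P2O5 in MeSO3H, 1:10 w/w), 0 °C → 40 °C, Ar; poured onto ice
Reagents that add atoms: none
Why: Proposed new method: methanesulfonic acid should protonate a ketal oxygen of 9 and cleave one C2–O bond to the aryl- and aryloxy-stabilised oxocarbenium ion 10, which loses a C3 proton to give the β-aryloxycinnamic acid 11 while P2O5 turns the carboxyl group into a mixed anhydride or acylium ion; the closest known reaction types are the acid cyclisation of β-aryloxycinnamic acids to flavones (Ruhemann synthesis) and the acid-catalysed ring–chain exchange of catechol ketals. Ring C then closes by a six-membered intramolecular Friedel–Crafts acylation that forms the C4–C4a bond and, after loss of the C4a proton, the benzopyranone. No stereocentre is formed, and the racemic ketal carbon of 9 becomes the sp2 carbon C2. The step needs two selectivities: which catechol oxygen stays in the ring, and ring A against ring B as the arene that is acylated. The first should be secured because the two ring-opened enol ethers interconvert through 10 and the ketal, yet only the oxygen on C8a has a free ortho carbon (C4a–H), the other being flanked by the C8a oxygen and the C7 methoxy group, so that all material should drain through the one irreversible acylation (Curtin–Hammett) and the other oxygen is left as the free 8-OH. The second should be secured because attack by ring B would have to close a five-membered indanone ring ortho to a carbon bearing two oxygens, whereas C4a is activated by the ortho enol-ether oxygen, the ortho C5 methoxy and the para C7 methoxy group, and its closure gives an aromatic (protonated) 4-pyranone.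

**Compound list**

1 | 5-ethynyl-1,2,3-trimethoxybenzene | C#Cc1cc(OC)c(OC)c(OC)c1 | starting material
2 | ethyl chloroformate | CCOC(=O)Cl | starting material
3 | lithium (3,4,5-trimethoxyphenyl)acetylide | [Li]C#Cc1cc(OC)c(OC)c(OC)c1 | intermediate (not isolated)
4 | ethyl 3-(3,4,5-trimethoxyphenyl)prop-2-ynoate | CCOC(=O)C#Cc1cc(OC)c(OC)c(OC)c1 | intermediate
5 | 3,4,5-trimethoxyphenol | COc1cc(O)cc(OC)c1OC | starting material
6 | 3,4,5-trimethoxycyclohexa-3,5-diene-1,2-dione (3,4,5-trimethoxy-1,2-benzoquinone) | COC1=CC(=O)C(=O)C(OC)=C1OC | intermediate (not isolated)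
7 | 3,4,5-trimethoxybenzene-1,2-diol | COc1cc(O)c(O)c(OC)c1OC | intermediate
8 | rac-ethyl 2-[4,5,6-trimethoxy-2-(3,4,5-trimethoxyphenyl)-1,3-benzodioxol-2-yl]acetate | CCOC(=O)CC1(c2cc(OC)c(OC)c(OC)c2)Oc2cc(OC)c(OC)c(OC)c2O1 | intermediate
9 | rac-2-[4,5,6-trimethoxy-2-(3,4,5-trimethoxyphenyl)-1,3-benzodioxol-2-yl]acetic acid | OC(=O)CC1(c2cc(OC)c(OC)c(OC)c2)Oc2cc(OC)c(OC)c(OC)c2O1 | intermediate
10 | [2-carboxy-1-(3,4,5-trimethoxyphenyl)ethylidene](2-hydroxy-3,4,5-trimethoxyphenyl)oxonium (ring-opened oxocarbenium ion) | OC(=O)CC(=[O+]c1cc(OC)c(OC)c(OC)c1O)c1cc(OC)c(OC)c(OC)c1 | intermediate (not isolated)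
11 | (2Z)-3-(2-hydroxy-3,4,5-trimethoxyphenoxy)-3-(3,4,5-trimethoxyphenyl)prop-2-enoic acid | OC(=O)/C=C(/c1cc(OC)c(OC)c(OC)c1)Oc1cc(OC)c(OC)c(OC)c1O | intermediate (not isolated)
12 | 8-hydroxy-5,6,7-trimethoxy-2-(3,4,5-trimethoxyphenyl)-4H-chromen-4-one | COc1cc(-c2cc(=O)c3c(OC)c(OC)c(OC)c(O)c3o2)cc(OC)c1OC | target

**Step count and risks**

Total steps: 5. Longest linear sequence: 4 (steps 2, 3, 4, 5).

Steps most likely to fail:

1. Step 5 (proposed new method). Ionisation of the ketal may be slow, so that the acylium ion is captured by ring B in a five-membered closure or by the free phenol as a lactone, or the ring-opened acid may decarboxylate before it acylates. The fallback uses known chemistry and sets out from catechol 7. Friedel–Crafts acylation with commercial (E)-3-(3,4,5-trimethoxyphenyl)acryloyl chloride in BF3·OEt2 (rt → 60 °C; O-acylation followed by Fries shift to the only free ring carbon) would give (E)-1-(2,3-dihydroxy-4,5,6-trimethoxyphenyl)-3-(3,4,5-trimethoxyphenyl)prop-2-en-1-one F1 as the chalcone. Oxidative cyclisation of F1 with I2 (cat.) in DMSO at 120 °C, in which only the hydroxyl next to the ketone can close a six-membered ring, would return to the route at target 12.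

2. Step 3. The electron-rich catecholate may be oxidised by traces of air, the second conjugate addition may stall and leave mixtures of open-chain isomers, or the free phenol may attack the ester instead of the alkene. The fallback sets out from catechol 7 and replaces conjugate addition by carbonyl condensation: acid-catalysed ketalisation with commercial ethyl 3-oxo-3-(3,4,5-trimethoxyphenyl)propanoate (TsOH cat., toluene, Dean–Stark) would give 8 directly, with no new compound on the way, and rejoins the route at 8.

3. Step 2. Over-oxidation, attack at a methoxy-bearing carbon with loss of methanol, or air oxidation of the catechol during work-up may erode the material. The fallback sets out from phenol 5. Ortho-formylation with MgCl2, Et3N and paraformaldehyde (MeCN, reflux) would give 2-hydroxy-4,5,6-trimethoxybenzaldehyde F2 at one of the two equivalent free ortho carbons. Dakin oxidation of F2 (H2O2, aq. NaOH, 0 °C → rt, Ar; then acidification) would rejoin the route at catechol 7.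

**Further compounds**

F1 | step 5 | (E)-1-(2,3-dihydroxy-4,5,6-trimethoxyphenyl)-3-(3,4,5-trimethoxyphenyl)prop-2-en-1-one | COc1cc(/C=C/C(=O)c2c(O)c(O)c(OC)c(OC)c2OC)cc(OC)c1OC
F0 | step 3 | none | none
F2 | step 2 | 2-hydroxy-4,5,6-trimethoxybenzaldehyde | COc1cc(O)c(C=O)c(OC)c1OC
A1 | direct plan | 2-(3,4,5-trimethoxyphenyl)-4H-pyran-4-one | COc1cc(-c2cc(=O)cco2)cc(OC)c1OC
A2 | direct plan | dimethyl squarate (3,4-dimethoxycyclobut-3-ene-1,2-dione) | COC1=C(OC)C(=O)C1=O
A3 | direct plan | rac-4-hydroxy-2,3-dimethoxy-4-[4-oxo-6-(3,4,5-trimethoxyphenyl)-4H-pyran-2-yl]cyclobut-2-en-1-one | COC1=C(OC)C(O)(c2cc(=O)cc(-c3cc(OC)c(OC)c(OC)c3)o2)C1=O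
A4 | direct plan | rac-4-(benzyloxy)-2,3-dimethoxy-4-[4-oxo-6-(3,4,5-trimethoxyphenyl)-4H-pyran-2-yl]cyclobut-2-en-1-one | COC1=C(OC)C(OCc2ccccc2)(c2cc(=O)cc(-c3cc(OC)c(OC)c(OC)c3)o2)C1=O
A5 | direct plan | 8-(benzyloxy)-5-hydroxy-6,7-dimethoxy-2-(3,4,5-trimethoxyphenyl)-4H-chromen-4-one | COc1cc(-c2cc(=O)c3c(O)c(OC)c(OC)c(OCc4ccccc4)c3o2)cc(OC)c1OC
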